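**Retrosynthetic overview**

- Feature: ring A (the indole that ends as the 2-carbaldehyde) bears carbon on two adjacent ring atoms, C2 (the formyl carbon) and C3 (the methine carbon that also holds C3 of rings B and C). An indol-2-yl boronate can take up both substituents in one operation.
- Disconnections: CHO ⇐ CH2OH ⇐ CH2OBn; the methine–C3(ring A) bond ⇐ a bis(indol-3-yl)methylium cation attacking C3 of the boronate; the C2(ring A)–CH2 bond ⇐ a 1,2-shift of the benzyloxymethyl group from boron to C2.
- Building blocks: 2-lithiated 1-SEM-indole, benzyloxymethyl pinacol boronate (benzyl alcohol plus the bromomethyl boronate), and the cation salt (3,3'-diindolylmethane, N-SEM protection, hydride abstraction).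
- Ring formation: none. Rings A, B and C are bought as indole and 3,3'-diindolylmethane; ring A is dearomatised and rearomatised within the key step. End game: hydrogenolysis, fluoride removal of three SEM groups, MnO2.

Key step: step 5

Remark: SEM = 2-(trimethylsilyl)ethoxymethyl. The target has no stereocentre; the two centres that appear in the key step are transient, racemic and lost on rearomatisation.

**Route**

Step 1
Reactants: 1 indole
Product: 3 1-SEM-indole (1-{[2-(trimethylsilyl)ethoxy]methyl}-1H-indole), via sodium indol-1-ide 2 (not isolated)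
Conditions: NaH, DMF, 0 °C; SEMCl, 0 °C → rt
Reagents that add atoms: 2-(trimethylsilyl)ethoxymethyl chloride (SEMCl), C[Si](C)(C)CCOCCl
Why: N-alkylation (SN2) of the dissociated sodium indolide by the chloromethyl ether in DMF, which should go at nitrogen and not at C3.

Step 2
Reactants: 4 3,3'-diindolylmethane
Product: 6 bis(1-SEM-indol-3-yl)methane, via disodium 3,3'-methylenebis(indol-1-ide) 5 (not isolated)
Conditions: NaH (2.4 equiv), DMF, 0 °C; SEMCl (2.2 equiv), 0 °C → rt
Reagents that add atoms: 2-(trimethylsilyl)ethoxymethyl chloride (SEMCl), C[Si](C)(C)CCOCCl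
Why: twofold N-alkylation (SN2) of the bis-indolide, the bridging CH2 being far less acidic than the two N–H groups.

Step 3
Reactants: 6 bis(1-SEM-indol-3-yl)methane
Product: 7 bis(1-SEM-indol-3-yl)methylium tetrafluoroborate
Conditions: Ph3CBF4 (1.0 equiv), CH2Cl2, 0 °C → rt, argon; Et2O (precipitation)
Reagents that add atoms: triphenylcarbenium tetrafluoroborate, F[B-](F)(F)F.c1ccc(cc1)[C+](c1ccccc1)c1ccccc1
Why: hydride abstraction by the trityl cation from the doubly indol-3-yl-substituted CH2, the best hydride donor in the molecule, which should be downhill because the vinylogous amidinium-type cation is far more stabilised than Ph3C+.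

Step 4
Reactants: 8 benzyl alcohol; 9 2-(bromomethyl)-4,4,5,5-tetramethyl-1,3,2-dioxaborolane
Product: 11 2-[(benzyloxy)methyl]-4,4,5,5-tetramethyl-1,3,2-dioxaborolane, via sodium benzyloxide 10 (not isolated)
Conditions: NaH, THF, 0 °C; 9, 0 °C → rt
Reagents that add atoms: none
Why: Williamson-type displacement of bromide at the α-boryl carbon by the alkoxide, a substitution that the neighbouring boron makes fast for α-halo boronic esters.

Step 5
Reactants: 3 1-SEM-indole; 11 2-[(benzyloxy)methyl]-4,4,5,5-tetramethyl-1,3,2-dioxaborolane; 7 bis(1-SEM-indol-3-yl)methylium tetrafluoroborate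
Product: 16 2-[(benzyloxy)methyl]-3-[bis(1-SEM-indol-3-yl)methyl]-1-SEM-indole, via 2-lithio-1-SEM-indole 12 (not isolated), via lithium indol-2-yl boronate complex 13 (not isolated), via trans-indoline-2-boronic ester 14 (not isolated), via 2-hydroxyindoline 15 (not isolated)
Conditions: n-BuLi (0.98 equiv), THF, −78 → −10 °C; 11, −78 → 0 °C; 7 in CH2Cl2, −78 °C → rt; then 2 M NaOH, 30% H2O2, 0 °C → rt; aq NH4Cl
Reagents that add atoms: none
Why: C2-lithiation of 3 (assisted by the SEM oxygen) and addition to the boron of 11 give the tetracoordinate boronate 13, whose C3, an enamine β-carbon made much more nucleophilic by the anionic boron, attacks the central carbon of cation 7 (methine–C3 bond); the 3H-indolium carbon C2 so formed pulls the benzyloxymethyl group over from boron (C2–CH2 bond) to give 14, NaOH/H2O2 replaces boron by hydroxyl (15), and loss of water across C2–C3 restores the indole. The closest known reaction type is the electrophile-induced three-component 1,2-metallate rearrangement of indol-2-yl boronate complexes with carbon electrophiles followed by oxidative rearomatisation, and heteroaryl boronate complexes are also known to combine with benzhydrylium-type carbenium ions, so the stabilised diarylcarbenium salt is a further member of a known electrophile family. No ring is closed. The two stereocentres of 14 (C2 and C3 of ring A) should form with the migrating group anti to the new C3 substituent, as the shift is stereospecific, but both are erased by the dehydration, so the product has none. The step needs attack at C3 and not at the boron-bearing C2, attack at the methine carbon of 7, and migration of the benzyloxymethyl group only; these should be secured by the enamine polarisation of the boronate, by the largest LUMO coefficient lying on the methine carbon, and by benzyloxymethyl being the sole carbon ligand on boron besides the indolyl group, since the pinacol oxygens do not migrate. Full N-protection of all three indoles removes any proton that could quench the boronate or trigger the shift by C3-protonation without the cation.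

Step 6
Reactants: 16 2-[(benzyloxy)methyl]-3-[bis(1-SEM-indol-3-yl)methyl]-1-SEM-indole
Product: 17 {3-[bis(1-SEM-indol-3-yl)methyl]-1-SEM-indol-2-yl}methanol
Conditions: H2 (1 atm), 10% Pd/C, EtOAc/EtOH, rt
Reagents that add atoms: none
Why: catalytic hydrogenolysis of the benzyl ether should cut the unhindered PhCH2–O bond, while the indol-2-ylmethyl C–O bond is shielded by the N-SEM group and the bulky C3 substituent, and the SEM groups and indole rings are inert to H2 over Pd/C at 1 atm.

Step 7
Reactants: 17 {3-[bis(1-SEM-indol-3-yl)methyl]-1-SEM-indol-2-yl}methanol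
Product: 18 {3-[bis(1H-indol-3-yl)methyl]-1H-indol-2-yl}methanol
Conditions: Bu4NF (1 M in THF, excess), H2NCH2CH2NH2, DMF, 80 °C
Reagents that add atoms: none
Why: fluoride-induced fragmentation of the three N-SEM groups (attack at silicon, loss of ethylene and formaldehyde), with ethylenediamine trapping formaldehyde so that N-hydroxymethyl groups do not persist, under non-acidic conditions that the tris(indolyl)methane and the indol-2-ylmethanol require.

Step 8
Reactants: 18 {3-[bis(1H-indol-3-yl)methyl]-1H-indol-2-yl}methanol
Product: 19 trisindolal (3-[bis(1H-indol-3-yl)methyl]-1H-indole-2-carbaldehyde)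
Conditions: activated MnO2 (excess), acetone, rt
Reagents that add atoms: none
Why: MnO2 oxidation of the activated (heterobenzylic) indol-2-ylmethanol should stop at the aldehyde and leave the free N–H indoles and the triarylmethine C–H untouched.

**Compound list**

1 | indole | c1ccc2[nH]ccc2c1 | starting material
2 | sodium indol-1-ide | [Na+].c1ccc2[n-]ccc2c1 | intermediate
3 | 1-SEM-indole (1-{[2-(trimethylsilyl)ethoxy]methyl}-1H-indole) | C[Si](C)(C)CCOCn1ccc2ccccc12 | intermediate
4 | 3,3'-diindolylmethane | C(c1c[nH]c2ccccc12)c1c[nH]c2ccccc12 | starting material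
5 | disodium 3,3'-methylenebis(indol-1-ide) | [Na+].[Na+].C(c1c[n-]c2ccccc12)c1c[n-]c2ccccc12 | intermediate
6 | bis(1-SEM-indol-3-yl)methane | C(c1cn(COCC[Si](C)(C)C)c2ccccc12)c1cn(COCC[Si](C)(C)C)c2ccccc12 | intermediate
7 | bis(1-SEM-indol-3-yl)methylium tetrafluoroborate | F[B-](F)(F)F.[CH+](c1cn(COCC[Si](C)(C)C)c2ccccc12)c1cn(COCC[Si](C)(C)C)c2ccccc12 | intermediate
8 | benzyl alcohol | OCc1ccccc1 | starting material
9 | 2-(bromomethyl)-4,4,5,5-tetramethyl-1,3,2-dioxaborolane | CC1(C)OB(CBr)OC1(C)C | starting material
10 | sodium benzyloxide | [Na+].[O-]Cc1ccccc1 | intermediate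
11 | 2-[(benzyloxy)methyl]-4,4,5,5-tetramethyl-1,3,2-dioxaborolane | CC1(C)OB(COCc2ccccc2)OC1(C)C | intermediate
12 | 2-lithio-1-SEM-indole | [Li]c1cc2ccccc2n1COCC[Si](C)(C)C | intermediate
13 | lithium [(benzyloxy)methyl](1-SEM-indol-2-yl)(pinacolato)borate | [Li+].CC1(C)O[B-](COCc2ccccc2)(c2cc3ccccc3n2COCC[Si](C)(C)C)OC1(C)C | intermediate
14 | 2-[(benzyloxy)methyl]-3-[bis(1-SEM-indol-3-yl)methyl]-2-(pinacolatoboryl)-1-SEM-indoline, benzyloxymethyl trans to the C3 substituent, racemic (one enantiomer drawn) | C[Si](C)(C)CCOCN1c2ccccc2[C@@H](C(c2cn(COCC[Si](C)(C)C)c3ccccc23)c2cn(COCC[Si](C)(C)C)c3ccccc23)[C@@]1(COCc1ccccc1)B1OC(C)(C)C(C)(C)O1 | intermediate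
15 | 2-[(benzyloxy)methyl]-3-[bis(1-SEM-indol-3-yl)methyl]-1-SEM-indolin-2-ol, hydroxyl cis to the C3 substituent, racemic (one enantiomer drawn) | C[Si](C)(C)CCOCN1c2ccccc2[C@@H](C(c2cn(COCC[Si](C)(C)C)c3ccccc23)c2cn(COCC[Si](C)(C)C)c3ccccc23)[C@@]1(COCc1ccccc1)O | intermediate
16 | 2-[(benzyloxy)methyl]-3-[bis(1-SEM-indol-3-yl)methyl]-1-SEM-indole | C[Si](C)(C)CCOCn1c(COCc2ccccc2)c(C(c2cn(COCC[Si](C)(C)C)c3ccccc23)c2cn(COCC[Si](C)(C)C)c3ccccc23)c2ccccc12 | intermediate
17 | {3-[bis(1-SEM-indol-3-yl)methyl]-1-SEM-indol-2-yl}methanol | C[Si](C)(C)CCOCn1c(CO)c(C(c2cn(COCC[Si](C)(C)C)c3ccccc23)c2cn(COCC[Si](C)(C)C)c3ccccc23)c2ccccc12 | intermediate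
18 | {3-[bis(1H-indol-3-yl)methyl]-1H-indol-2-yl}methanol | OCc1[nH]c2ccccc2c1C(c1c[nH]c2ccccc12)c1c[nH]c2ccccc12 | intermediate
19 | trisindolal | O=Cc1[nH]c2ccccc2c1C(c1c[nH]c2ccccc12)c1c[nH]c2ccccc12 | target

**Step count and risks**

Total steps: 8. Longest linear sequence: 6 steps (4 → 6 → 7 → 16 → 17 → 18 → 19; steps 2, 3, 5, 6, 7, 8).

Steps most likely to fail:

1. Step 5. The electron-rich boronate may transfer an electron to the cation instead of forming the C–C bond, which would give homocoupled material. Attack at the crowded methine carbon may be so slow that the boronate decays on warming. The α-oxygenated group may migrate sluggishly, so that boron is lost without the shift. The fallback forms the two bonds in separate operations by known chemistry. It sets out from 3 and comes back at 16. Compound 3 is lithiated as before to 12 and trapped at −78 °C with benzyl chloromethyl ether (ClCH2OCH2Ph) to give 2-[(benzyloxy)methyl]-1-SEM-indole F1. F1 is then alkylated at its free C3 by salt 7 in MeCN with 2,6-di-tert-butylpyridine as proton trap (rt → 50 °C), the classical Friedel–Crafts addition of an indole to a bis(indolyl)methylium ion, which should give 16 directly.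

2. Step 3. The trityl cation may take hydride from the N,O-acetal CH2 of a SEM group or alkylate an indole ring instead of abstracting the bridging hydride, or the transfer may stall and the salt hydrolyse on isolation. The fallback builds the cation by condensation instead of oxidation. It sets out from 3 and comes back at 7. Vilsmeier–Haack formylation of 3 (POCl3, DMF, 0 °C → rt) should give dimethyl[(1-SEM-indol-3-yl)methylidene]ammonium dichlorophosphate F2, which is not isolated and is hydrolysed with aqueous NaOH to 1-SEM-indole-3-carbaldehyde F3. F3 is then condensed with one equivalent of 3 and one equivalent of HBF4·OEt2 in Et2O/CH2Cl2 at 0 °C over 4 Å sieves (hydroxyalkylation at C3, then ionisation of the carbinol), and salt 7 should precipitate.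

3. Step 6. Hydrogenolysis may occur on the wrong side of the ether oxygen, cutting the indol-2-ylmethyl C–O bond to leave a 2-methylindole, or turnover may be slow on the hindered substrate. The fallback changes the order and the mechanism of debenzylation. It sets out from 16 and comes back at 18. The three SEM groups are removed first (Bu4NF, ethylenediamine, DMF, 80 °C) to give 2-[(benzyloxy)methyl]-3-[bis(1H-indol-3-yl)methyl]-1H-indole F4. F4 is then cleaved with Na in NH3(l)/THF at −78 °C and quenched with NH4Cl. The three N–H groups are deprotonated to indolides that resist electron uptake, so the electron should enter the phenyl ring and break the PhCH2–O bond, giving 18.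

**Further compounds**

F1 | step 5 | 2-[(benzyloxy)methyl]-1-SEM-indole | C[Si](C)(C)CCOCn1c(COCc2ccccc2)cc2ccccc12
F2 | step 3 | dimethyl[(1-SEM-indol-3-yl)methylidene]ammonium dichlorophosphate | C[N+](C)=Cc1cn(COCC[Si](C)(C)C)c2ccccc12.[O-]P(=O)(Cl)Cl
F3 | step 3 | 1-SEM-indole-3-carbaldehyde | O=Cc1cn(COCC[Si](C)(C)C)c2ccccc12
F4 | step 6 | 2-[(benzyloxy)methyl]-3-[bis(1H-indol-3-yl)methyl]-1H-indole | C(OCc1ccccc1)c1[nH]c2ccccc2c1C(c1c[nH]c2ccccc12)c1c[nH]c2ccccc12
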